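## Analysis of the target

The target is a mulberry-type adduct built on a 1-methylcyclohexene. The ring is numbered here C1 (methyl-bearing alkene carbon), C2 (alkene CH), C3 (CH carrying the 6-hydroxy-2-(3,5-dihydroxyphenyl)benzofuran-5-yl group), C4 (CH carrying, through the ketone carbon C7, the 2,4-dihydroxy-3-prenylphenyl ring A), C5 (CH carrying the 2,4-dihydroxyphenyl group) and C6 (CH2). C3, C4 and C5 are three contiguous stereocentres. Read from the SMILES they are (3R,4R,5S), the all-trans array: the aroyl group is trans to both flanking aryl groups, the two aryl groups are cis to each other, and all three substituents can be equatorial on the half-chair. The sensitive groups are seven free phenols, a prenyl group flanked by two phenolic oxygens (acid closes it to a chroman), a ketone within reach of the ortho hydroxyls of the C3 and C5 aryl groups (acid ketalisation) and an epimerisable C4–H. The synthesis is hard because three crowded, differently arylated carbons must be set in absolute terms, and because nothing in the ring tells the alkene to sit at C1=C2 rather than in conjugation with the C3 aryl group. The strategy rests on one feature. C3 is benzylic to benzofuran C5, which has the C6 oxygen ortho and the furan oxygen O1 (on C7a) para, so C3 carries a cation well. Its ring neighbour C2 is the CH end of the only ring alkene, so a silyl group on C2 in an open-chain precursor lets C2 attack C3 and leaves the alkene at C1=C2.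

## Retrosynthetic reasoning

Protecting groups. Target 43 is traced to pentasilyl ether 42 and this to bis-MOM ether 41. Ring A carries MOM ethers because an aryllithium with an ortho silyloxy group would suffer silyl migration. The five other phenols carry triisopropylsilyl ethers, which survive amide bases, peroxide, hydride and Lewis acid. The acid step comes first, while the ortho oxygens of the C3 and C5 aryl groups are still silylated and cannot ketalise C7. The last step is then a buffered fluoride treatment.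

C7–C1' bond. Ketone 41 is cut between C7 and ring A, giving carbinol 40 and from it aldehyde 38 and aryllithium 39, made from bromide 32. The cut is made here so that the acid-sensitive prenylated ring enters after the Lewis acid step, and so that the C4 substituent can be a simple ester during ring formation.

C4 oxidation level. Aldehyde 38 comes from alcohol 36 and this from ester 35. The aldehyde is the stage at which a mild base can correct C4 toward the all-equatorial isomer.

C2–C3 bond (key disconnection). Ester 35 is opened between C2 and C3 to β-hydroxy ester 34. This is the one ring bond whose formation from a C3 cation and a C2 vinylsilane fixes the alkene position, and it leaves a precursor in which only C5 must be set beforehand. The forward step has to ionise C3, close the six-membered ring and place the C3 aryl group cis to the C5 aryl group.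

C3–C4 bond. Compound 34 is an aldol adduct of ester 20 (as enolate 33) and aldehyde 28. The aldol joins the two halves and supplies the hydroxyl that later leaves. The carbinol configuration is irrelevant, and C4 is biased by the C5 centre.

C4 insertion and C5–C6 bond. Ester 20 is the one-carbon homologue of acid 17 (through diazoketone 19). Acid 17 comes from imide 15, which is cut at C5–C6 into arylacetyl imide 13 and allylic bromide 7. At this point C5 is alpha to a carbonyl, so an auxiliary-directed alkylation can set it. This is the only stereocentre of the route set by a reagent rather than by the substrate.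

Bromide 7. It comes from alcohol 6, this from vinyl iodide 3, and this from alkyne 1. A chelation-controlled anti carbometalation fixes the Z geometry, and iodine is exchanged for silicon with retention.

Imide 13. It is assembled from acid 10 and auxiliary 11, and 10 is the silylated form of acid 8.

Aldehyde 28. Silyl ether 28 comes from phenol 27. The furan ring of 27 is cut at C2–C3 and O1–C2 into iodophenol 25 and alkyne 23 (coupling, then cyclisation). Iodophenol 25 is made from 24, and alkyne 23 from aldehyde 22 and diol 21.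

Bromide 32. It comes from 30 and this from 29. The bromine marks C1', and metalation between the two MOM ethers places the prenyl group at C3'.

## Alternatives that were turned down

Alternative 1: ring expansion of a donor–acceptor vinylcyclobutane.
- Disconnection: the C3–C4 bond is cut and C4 is tied to C1 instead. This gives cyclobutane A2 (ring atoms C4, C5, C6, C1), with methyl and the E-styryl arm C2=C3–benzofuranyl on C1 and the ring A ketone on C4.
- Forward key step: Sc(OTf)3 or heat would heterolyse the strained C1–C4 bond to an enolate at C4 and an allyl cation over C1–C2–C3. C4 would reclose on C3 to give A1, the all-trans cyclohexene as its hexakis(methoxymethyl) ether with the 2'-hydroxyl free.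
- For it: ring A and the ketone are present before the ring is made, so no late addition to a hindered C4 carbonyl is needed. C3 and C4 are set together, strain release drives the step, and the alkene arrives at C1=C2 by the allyl shift. On convergence and on the number of steps after the key step it is stronger than the chosen route.
- Against it: A2 is harder to make than the ring it delivers. A cyclobutane with a quaternary C1 beside the C4 and C5 centres has no dependable enantioselective preparation. The zwitterion can also fragment across C4–C5 and C6–C1, which destroys C5. Sc(OTf)3 meets six acetals and a prenyl group, and the final removal of six MOM ethers from the free ketone invites ketal and chroman formation.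
- Comparison: the chosen route reaches 34 by standard reactions only and sets C5 with an auxiliary, so the uncertainty is confined to one step.

Alternative 2: benzannulation that builds ring A.
- Disconnection: ring A is taken apart at C1'–C2', C2'–C3' and C4'–C5'. This gives diazo enone A4, which already contains the complete cyclohexene with C7 as a silylated carbinol, and prenyl siloxyalkyne A5.
- Forward key step: irradiation of A4 gives a vinylketene by Wolff rearrangement. Cycloaddition with A5, four-electron ring opening and six-electron closure give phenol A3.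
- For it: the prenyl group is placed between the two oxygens with full regiocontrol, the two ring A oxygens come out differentiated, and ring A needs no acid-labile protecting group. On that last point it is stronger than the chosen route, which must remove two MOM ethers in step 23.
- Against it: the key step is spent on the part of the molecule that the chosen route obtains in two steps (bromide 32). A4 still holds all three stereocentres and the ring alkene and needs a full synthesis of its own. A diazo enone has to be built on the hindered C4 substituent and photolysed beside a strongly absorbing 2-arylbenzofuran. Afterwards C7 must be unmasked and oxidised, and A5 is a labile ynol ether.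
- Comparison: it is several steps longer and does nothing for the stereochemical problem, which the chosen strategy addresses directly.

Alternative 3: enol silane closure onto a C5 cation.
- Disconnection: the C4–C5 bond is cut. This gives open-chain ketone A7, with C3 already set, a Z-trisubstituted alkene C1=C2 and a benzylic acetate at C5.
- Forward key step: Me3SiOTf with Et3N would form the silyl enol ether at C4 and ionise the C5 acetate, and C4 would attack C5 to give A6, the hepta-TBS ether of the target.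
- For it: C4 and C5 are set in the ring closure with both new substituents free to go equatorial, and A6 is one fluoride step from the target with no acid step at all. On end-game length and on direct control of C4 it is stronger than the chosen route.
- Against it: A7 is long and delicate. C3 must be set enantioselectively in an open chain, the Z-trisubstituted alkene must be made between C3 and C6, and ring A with its prenyl group and seven silyl ethers is carried through every step. The C5 cation has allylic C6 protons and can eliminate to a conjugated diene more easily than the C3 cation of the chosen route can lose the C4 proton. The ring A ketone beside an ortho silyloxy group enolises slowly.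
- Comparison: the chosen strategy has a short, standard route to its precursor, a nucleophile that needs no activation and an alkene position fixed by silicon. It pays with four functional-group steps after the ring closure.

Key step: step 18

Remark: TIPS = triisopropylsilyl, TIPSO = triisopropylsilyloxy, MOM = methoxymethyl. The cyclohexene numbering C1–C6 of the analysis is used in the names of ring compounds.

## Steps

Step 1
Reactants: 1 prop-2-yn-1-ol
Product: 3 (Z)-3-iodo-2-methylprop-2-en-1-ol, via vinylmagnesium chelate 2 (not isolated)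
Conditions: MeMgBr (2.5 equiv), CuI (0.1 equiv), Et2O/THF, −10 °C → rt; then I2, −10 °C
Reagents that add atoms: methylmagnesium bromide, C[Mg]Br; iodine, II
Why: Copper-catalysed anti carbomagnesiation of the propargylic alkoxide puts methyl on C2 and magnesium on C3 in a five-membered chelate, so the metal and then iodine end up cis to CH2OH; iodinolysis proceeds with retention.

Step 2
Reactants: 3 (Z)-3-iodo-2-methylprop-2-en-1-ol
Product: 6 (Z)-2-methyl-3-(trimethylsilyl)prop-2-en-1-ol, via dilithio species 4 (not isolated), via bis-silylated ether 5 (not isolated)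
Conditions: t-BuLi (3.1 equiv), Et2O, −78 °C; then Me3SiCl (2.5 equiv), −78 °C → rt; then aq. citric acid, MeOH
Reagents that add atoms: chlorotrimethylsilane, C[Si](C)(C)Cl
Why: Deprotonation and iodine–lithium exchange give a configurationally stable vinyllithium that is silylated with retention; the O-silyl group is lost on mild acid work-up while the vinylsilane stays.

Step 3
Reactants: 6 (Z)-2-methyl-3-(trimethylsilyl)prop-2-en-1-ol
Product: 7 (Z)-(3-bromo-2-methylprop-1-en-1-yl)trimethylsilane
Conditions: CBr4, PPh3, CH2Cl2, 0 °C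
Reagents that add atoms: carbon tetrabromide, BrC(Br)(Br)Br
Why: Appel bromination of a primary allylic alcohol under neutral conditions, which avoids protodesilylation and leaves the alkene geometry untouched.

Step 4
Reactants: 8 2,4-dihydroxyphenylacetic acid
Product: 10 [2,4-bis(TIPSO)phenyl]acetic acid, via silyl ester 9 (not isolated)
Conditions: i-Pr3SiCl (3.3 equiv), imidazole, DMF, rt; then K2CO3 (1 equiv), MeOH/H2O, 0 °C; citric acid
Reagents that add atoms: chlorotriisopropylsilane, CC(C)[Si](Cl)(C(C)C)C(C)C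
Why: Exhaustive silylation followed by selective hydrolysis of the much more labile silyl ester; the bulky aryl silyl ethers are chosen to survive the peroxide, base and Lewis acid steps ahead.

Step 5
Reactants: 10 [2,4-bis(TIPSO)phenyl]acetic acid; 11 (R)-4-benzyl-1,3-oxazolidin-2-one
Product: 13 (R)-4-benzyl-3-{[2,4-bis(TIPSO)phenyl]acetyl}-1,3-oxazolidin-2-one, via pivalic mixed anhydride 12 (not isolated)
Conditions: t-BuCOCl, Et3N, THF, −20 °C; then 11, LiCl, rt
Reagents that add atoms: none
Why: N-Acylation of the oxazolidinone through the mixed pivalic anhydride, a standard one-flask imide synthesis that tolerates the aryl silyl ethers.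

Step 6
Reactants: 13 (R)-4-benzyl-3-{[2,4-bis(TIPSO)phenyl]acetyl}-1,3-oxazolidin-2-one; 7 (Z)-(3-bromo-2-methylprop-1-en-1-yl)trimethylsilane
Product: 15 (R)-4-benzyl-3-[(2R,4Z)-2-(2,4-bis(TIPSO)phenyl)-4-methyl-5-(trimethylsilyl)pent-4-enoyl]-1,3-oxazolidin-2-one, via sodium enolate 14 (not isolated)
Conditions: NaN(SiMe3)2 (1.05 equiv), THF, −78 °C; then 7, −78 → −40 °C
Reagents that add atoms: none
Why: Oxazolidinone-directed alkylation: the chelated Z-enolate is shielded on one face by the benzyl group and the reactive allylic bromide enters from the other, which sets the future C5 in the sense required (2R here); a slight deficit of base guards the acidic α-aryl product against epimerisation.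

Step 7
Reactants: 15 the alkylated imide
Product: 17 (2R,4Z)-2-[2,4-bis(TIPSO)phenyl]-4-methyl-5-(trimethylsilyl)pent-4-enoic acid, via peroxy acid 16 (not isolated)
Conditions: LiOH, H2O2, THF/H2O, 0 °C; then aq. Na2SO3; then HCl to pH 3
Reagents that add atoms: hydrogen peroxide, OO
Why: Hydroperoxide attacks the exocyclic imide carbonyl selectively and the peroxy acid is reduced by sulfite; the mild, weakly basic conditions should spare the α-aryl stereocentre and the aryl TIPS ethers, and the auxiliary is recovered.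

Step 8
Reactants: 17 the (2R)-acid
Product: 19 (3R,5Z)-1-diazo-3-[2,4-bis(TIPSO)phenyl]-5-methyl-6-(trimethylsilyl)hex-5-en-2-one, via isobutyl carbonic anhydride 18 (not isolated)
Conditions: i-BuOCOCl, N-methylmorpholine, THF, −20 °C; then CH2N2, Et2O, −20 → 0 °C
Reagents that add atoms: diazomethane, C=[N+]=[N-]
Why: First half of the Arndt–Eistert homologation; activation as the mixed carbonic anhydride at low temperature with a weak base is the variant least prone to ketene formation and racemisation of an α-aryl acid.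

Step 9
Reactants: 19 the diazoketone
Product: 20 methyl (3S,5Z)-3-[2,4-bis(TIPSO)phenyl]-5-methyl-6-(trimethylsilyl)hex-5-enoate
Conditions: PhCO2Ag (0.1 equiv), Et3N, MeOH/THF, rt, dark
Reagents that add atoms: methanol, CO
Why: Wolff rearrangement: the stereogenic carbon migrates with retention and the ketene is trapped by methanol, which inserts the C4 methylene; the descriptor changes to S only because the priorities change.

Step 10
Reactants: 21 3,5-dihydroxybenzaldehyde
Product: 22 3,5-bis(TIPSO)benzaldehyde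
Conditions: i-Pr3SiCl, imidazole, DMF, rt
Reagents that add atoms: chlorotriisopropylsilane, CC(C)[Si](Cl)(C(C)C)C(C)C
Why: Routine silylation of two unhindered phenols.

Step 11
Reactants: 22 3,5-bis(TIPSO)benzaldehyde
Product: 23 1-ethynyl-3,5-bis(TIPSO)benzene
Conditions: Me3SiCHN2, LiN(i-Pr)2, THF, −78 °C → rt
Reagents that add atoms: trimethylsilyldiazomethane, C[Si](C)(C)C=[N+]=[N-]
Why: Colvin rearrangement: addition of the lithiated diazo reagent, Peterson-type elimination and 1,2-shift in the alkylidene carbene give the terminal alkyne without the carbonate/methanol medium that would endanger aryl silyl ethers.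

Step 12
Reactants: 24 2,4-dihydroxybenzaldehyde
Product: 25 2,4-dihydroxy-5-iodobenzaldehyde
Conditions: ICl, AcOH, rt
Reagents that add atoms: iodine monochloride, ClI
Why: Electrophilic iodination goes to C5, para to the 2-hydroxyl and ortho to the 4-hydroxyl and less hindered than C3; the isomer is purified by crystallisation.

Step 13
Reactants: 25 2,4-dihydroxy-5-iodobenzaldehyde; 23 1-ethynyl-3,5-bis(TIPSO)benzene
Product: 27 2-[3,5-bis(TIPSO)phenyl]-6-hydroxy-1-benzofuran-5-carbaldehyde, via alkynylphenol 26 (not isolated)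
Conditions: PdCl2(PPh3)2 (3 mol%), CuI (6 mol%), Et3N, DMF, rt then 70 °C
Reagents that add atoms: none
Why: Sonogashira coupling followed by 5-endo-dig cyclisation of the phenol ortho to the alkyne; the other hydroxyl is hydrogen-bonded to the aldehyde and not positioned to cyclise, so the benzofuran forms with the formyl group at C5 and the free hydroxyl at C6.

Step 14
Reactants: 27 the 6-hydroxybenzofuran-5-carbaldehyde
Product: 28 2-[3,5-bis(TIPSO)phenyl]-6-(TIPSO)-1-benzofuran-5-carbaldehyde
Conditions: i-Pr3SiOTf, 2,6-lutidine, CH2Cl2, 0 °C → rt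
Reagents that add atoms: triisopropylsilyl trifluoromethanesulfonate, CC(C)[Si](OS(=O)(=O)C(F)(F)F)(C(C)C)C(C)C
Why: The silyl triflate overcomes the hydrogen bond of the salicylaldehyde-type phenol; the bulky ether on this oxygen is wanted for the key step.

Step 15
Reactants: 29 4-bromobenzene-1,3-diol
Product: 30 1-bromo-2,4-bis(methoxymethoxy)benzene
Conditions: MeOCH2Cl, i-Pr2NEt, CH2Cl2, 0 °C → rt
Reagents that add atoms: chloromethyl methyl ether, COCCl
Why: Routine acetal protection; MOM ethers direct the next metalation and, unlike silyl ethers, do not migrate to an ortho carbanion.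

Step 16
Reactants: 30 1-bromo-2,4-bis(methoxymethoxy)benzene
Product: 32 1-bromo-2,4-bis(methoxymethoxy)-3-(3-methylbut-2-en-1-yl)benzene, via aryllithium 31 (not isolated)
Conditions: LiN(i-Pr)2, THF, −78 °C; then prenyl bromide, −78 °C → rt
Reagents that add atoms: 1-bromo-3-methylbut-2-ene, CC(C)=CCBr
Why: Directed ortho-metalation with a lithium amide, which deprotonates the position flanked by both MOM ethers without attacking the bromine; that lithio species is meta to bromine, so no aryne can form, and it is alkylated by the allylic bromide.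

Step 17
Reactants: 20 the homologated methyl ester; 28 the benzofuran-5-carbaldehyde
Product: 34 methyl (3S,5Z)-3-[2,4-bis(TIPSO)phenyl]-2-{hydroxy[2-(3,5-bis(TIPSO)phenyl)-6-(TIPSO)-1-benzofuran-5-yl]methyl}-5-methyl-6-(trimethylsilyl)hex-5-enoate (ring C5 = S; diastereomers at ring C3 and C4), via lithium enolate 33 (not isolated)
Conditions: LiN(i-Pr)2, THF, −78 °C; then 28, −78 °C; AcOH quench at −78 °C
Reagents that add atoms: none
Why: Lithium ester enolate aldol addition to a non-enolisable aldehyde, quenched cold to prevent retro-aldol and silyl transfer to the new alkoxide; C4 is created here, and the enolate conformer with C5–H eclipsing the double bond should be attacked anti to the large aryl group, which is the 4,5-relationship of the target (4R); the carbinol centre is left uncontrolled because step 18 erases it.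

Step 18
Reactants: 34 the β-hydroxy ester
Product: 35 methyl (3R,5S)-5-[2,4-bis(TIPSO)phenyl]-3-[2-(3,5-bis(TIPSO)phenyl)-6-(TIPSO)-1-benzofuran-5-yl]-1-methylcyclohex-1-ene-4-carboxylate (C4 epimers, 4R expected to predominate)
Conditions: SnCl4 (1.2 equiv), 2,6-di-tert-butyl-4-methylpyridine (0.2 equiv), CH2Cl2, −78 → −40 °C; aq. NaHCO3
Reagents that add atoms: none
Why: Proposed new method: SnCl4 should ionise the C3 hydroxyl of 34 to a benzylic cation stabilised by the ortho silyloxy oxygen on benzofuran C6 and the para ring oxygen O1; the Z-vinylsilane then attacks through its silicon-bearing carbon C2, which places the charge on tertiary C1, beta to silicon, and loss of the Me3Si group to chloride leaves the alkene at C1=C2 and nowhere else. The closest known reaction type is the vinylsilane-terminated cationic cyclisation in the endocyclic mode started from acetals or iminium ions; a benzylic alcohol as initiator of such a closure is the untested part. The single ring closes in a 6-endo-trig mode with respect to the vinylsilane (both alkene carbons become ring atoms), and the Z geometry holds silicon on the C6 side so that the new C2–C3 bond replaces the C–Si bond with retention. C3 is the only new stereocentre and is controlled by C5 through a chair-like transition state in which the C5 aryl group and the benzofuranyl group of the planar cation are both equatorial, which gives the 3,5-cis and hence 3R configuration. The step needs ring closure to outrun loss of the C4 proton (alkylidene ester) and retro-aldol cleavage; the intramolecular six-membered trap, the low temperature and the 2,2-disubstituted vinylsilane serve this, and the hindered pyridine removes adventitious acid that could protodesilylate the alkene. Friedel–Crafts closure on the C5 aryl group is not expected because its only reachable ring position is meta to both silyloxy groups, and the bulky TIPS ether on the benzofuran oxygen should keep that oxygen from closing onto C1 or being lost to a quinone methide. C4 is not touched, so the C4 ratio of 34 is carried into 35.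

Step 19
Reactants: 35 the cyclohexene methyl ester
Product: 36 the corresponding C4 hydroxymethyl compound, [(3R,5S)-5-(2,4-bis(TIPSO)phenyl)-3-(2-(3,5-bis(TIPSO)phenyl)-6-(TIPSO)-1-benzofuran-5-yl)-1-methylcyclohex-1-en-4-yl]methanol (C4 epimers)
Conditions: i-Bu2AlH (3 equiv), CH2Cl2, −78 → 0 °C; aq. potassium sodium tartrate
Reagents that add atoms: none
Why: Hydride reduction of the ester to the primary alcohol; aryl silyl ethers and the alkene are inert, and full reduction followed by reoxidation is more dependable on this hindered ester than a stop at the aldehyde.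

Step 20
Reactants: 36 the primary alcohol
Product: 38 (3R,4R,5S)-5-[2,4-bis(TIPSO)phenyl]-3-[2-(3,5-bis(TIPSO)phenyl)-6-(TIPSO)-1-benzofuran-5-yl]-1-methylcyclohex-1-ene-4-carbaldehyde (all-trans), via aldehyde epimer mixture 37 (not isolated)
Conditions: Dess–Martin periodinane, NaHCO3, CH2Cl2, 0 °C → rt; then DBU (0.2 equiv), CH2Cl2, rt
Reagents that add atoms: none
Why: Dess–Martin oxidation, then amidine-catalysed equilibration of the aldehyde through its enol; the all-trans isomer with the formyl group equatorial between two equatorial aryl groups should be the more stable one, so residual 4S epimer is funnelled to (4R)-38 without touching C3 or C5.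

Step 21
Reactants: 32 the ring A bromide; 38 the all-trans aldehyde
Product: 40 [2,4-bis(methoxymethoxy)-3-(3-methylbut-2-en-1-yl)phenyl][(3R,4R,5S)-5-(2,4-bis(TIPSO)phenyl)-3-(2-(3,5-bis(TIPSO)phenyl)-6-(TIPSO)-1-benzofuran-5-yl)-1-methylcyclohex-1-en-4-yl]methanol (carbinol epimers), via aryllithium 39 (not isolated)
Conditions: 32 (2 equiv), n-BuLi, THF, −78 °C; then 38, −78 → −40 °C; aq. NH4Cl
Reagents that add atoms: none
Why: Bromine–lithium exchange gives an aryllithium held by the ortho MOM ether, which adds 1,2 to the aldehyde; the new carbinol centre is formed as a mixture and is removed in the next step.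

Step 22
Reactants: 40 the carbinol
Product: 41 the corresponding ketone, the bis-MOM penta-TIPS ether of the target
Conditions: Dess–Martin periodinane, NaHCO3, CH2Cl2, rt
Reagents that add atoms: none
Why: Dess–Martin oxidation of a benzylic secondary alcohol under buffered, non-acidic conditions that spare the prenyl group, the acetals and the silyl ethers; C4 is already in its more stable configuration.

Step 23
Reactants: 41 the protected ketone
Product: 42 the penta-TIPS ether of the target with both ring A hydroxyls free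
Conditions: aq. HCl (3 M), MeOH/THF, rt → 40 °C
Reagents that add atoms: none
Why: Acid-catalysed acetal cleavage; both MOM ethers sit on a ring deactivated by the ketone, which makes the phenol a good leaving group, and the step is run while the ortho oxygens of the C3 and C5 aryl groups are still silylated, so that C7 cannot be ketalised.

Step 24
Reactants: 42 the penta-TIPS ether
Product: 43 the target, [(3R,4R,5S)-5-(2,4-dihydroxyphenyl)-3-(2-(3,5-dihydroxyphenyl)-6-hydroxy-1-benzofuran-5-yl)-1-methylcyclohex-1-en-4-yl][2,4-dihydroxy-3-(3-methylbut-2-en-1-yl)phenyl]methanone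
Conditions: Bu4NF (6 equiv), AcOH (6 equiv), THF, 0 °C → rt
Reagents that add atoms: none
Why: Fluoride cleavage of five aryl silyl ethers; acetic acid keeps the medium near neutral so that the polyphenol is neither oxidised as a phenoxide nor exposed to strong acid.

## Compound list

1 | prop-2-yn-1-ol | C#CCO | starting material
2 | bromomagnesium (Z)-3-(bromomagnesio)-2-methylprop-2-en-1-olate (vinylmagnesium chelate) | Br[Mg]OC/C(C)=C\[Mg]Br | intermediate
3 | (Z)-3-iodo-2-methylprop-2-en-1-ol | OC/C(C)=C\I | intermediate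
4 | lithium (Z)-3-lithio-2-methylprop-2-en-1-olate | [Li]OC/C(C)=C\[Li] | intermediate
5 | (Z)-trimethyl[2-methyl-3-(trimethylsilyloxy)prop-1-en-1-yl]silane | C[Si](C)(C)OC/C(C)=C\[Si](C)(C)C | intermediate
6 | (Z)-2-methyl-3-(trimethylsilyl)prop-2-en-1-ol | OC/C(C)=C\[Si](C)(C)C | intermediate
7 | (Z)-(3-bromo-2-methylprop-1-en-1-yl)trimethylsilane | BrC/C(C)=C\[Si](C)(C)C | intermediate
8 | 2,4-dihydroxyphenylacetic acid | OC(=O)Cc1ccc(O)cc1O | starting material
9 | triisopropylsilyl [2,4-bis(triisopropylsilyloxy)phenyl]acetate | CC(C)[Si](C(C)C)(C(C)C)OC(=O)Cc1ccc(O[Si](C(C)C)(C(C)C)C(C)C)cc1O[Si](C(C)C)(C(C)C)C(C)C | intermediate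
10 | [2,4-bis(triisopropylsilyloxy)phenyl]acetic acid | OC(=O)Cc1ccc(O[Si](C(C)C)(C(C)C)C(C)C)cc1O[Si](C(C)C)(C(C)C)C(C)C | intermediate
11 | (R)-4-benzyl-1,3-oxazolidin-2-one | O=C1OC[C@@H](Cc2ccccc2)N1 | starting material
12 | [2,4-bis(triisopropylsilyloxy)phenyl]acetic pivalic anhydride | CC(C)(C)C(=O)OC(=O)Cc1ccc(O[Si](C(C)C)(C(C)C)C(C)C)cc1O[Si](C(C)C)(C(C)C)C(C)C | intermediate
13 | (R)-4-benzyl-3-{[2,4-bis(triisopropylsilyloxy)phenyl]acetyl}-1,3-oxazolidin-2-one | O=C1OC[C@@H](Cc2ccccc2)N1C(=O)Cc1ccc(O[Si](C(C)C)(C(C)C)C(C)C)cc1O[Si](C(C)C)(C(C)C)C(C)C | intermediate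
14 | sodium (Z)-enolate of 13 | O=C1OC[C@@H](Cc2ccccc2)N1/C(O[Na])=C/c1ccc(O[Si](C(C)C)(C(C)C)C(C)C)cc1O[Si](C(C)C)(C(C)C)C(C)C | intermediate
15 | (R)-4-benzyl-3-[(2R,4Z)-2-(2,4-bis(triisopropylsilyloxy)phenyl)-4-methyl-5-(trimethylsilyl)pent-4-enoyl]-1,3-oxazolidin-2-one | O=C1OC[C@@H](Cc2ccccc2)N1C(=O)[C@@H](c1ccc(O[Si](C(C)C)(C(C)C)C(C)C)cc1O[Si](C(C)C)(C(C)C)C(C)C)C/C(C)=C\[Si](C)(C)C | intermediate
16 | (2R,4Z)-2-[2,4-bis(triisopropylsilyloxy)phenyl]-4-methyl-5-(trimethylsilyl)pent-4-eneperoxoic acid | OOC(=O)[C@@H](c1ccc(O[Si](C(C)C)(C(C)C)C(C)C)cc1O[Si](C(C)C)(C(C)C)C(C)C)C/C(C)=C\[Si](C)(C)C | intermediate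
17 | (2R,4Z)-2-[2,4-bis(triisopropylsilyloxy)phenyl]-4-methyl-5-(trimethylsilyl)pent-4-enoic acid | OC(=O)[C@@H](c1ccc(O[Si](C(C)C)(C(C)C)C(C)C)cc1O[Si](C(C)C)(C(C)C)C(C)C)C/C(C)=C\[Si](C)(C)C | intermediate
18 | mixed anhydride of 17 with isobutyl hydrogen carbonate | CC(C)COC(=O)OC(=O)[C@@H](c1ccc(O[Si](C(C)C)(C(C)C)C(C)C)cc1O[Si](C(C)C)(C(C)C)C(C)C)C/C(C)=C\[Si](C)(C)C | intermediate
19 | (3R,5Z)-1-diazo-3-[2,4-bis(triisopropylsilyloxy)phenyl]-5-methyl-6-(trimethylsilyl)hex-5-en-2-one | [N-]=[N+]=CC(=O)[C@@H](c1ccc(O[Si](C(C)C)(C(C)C)C(C)C)cc1O[Si](C(C)C)(C(C)C)C(C)C)C/C(C)=C\[Si](C)(C)C | intermediate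
20 | methyl (3S,5Z)-3-[2,4-bis(triisopropylsilyloxy)phenyl]-5-methyl-6-(trimethylsilyl)hex-5-enoate | COC(=O)C[C@@H](c1ccc(O[Si](C(C)C)(C(C)C)C(C)C)cc1O[Si](C(C)C)(C(C)C)C(C)C)C/C(C)=C\[Si](C)(C)C | intermediate
21 | 3,5-dihydroxybenzaldehyde | O=Cc1cc(O)cc(O)c1 | starting material
22 | 3,5-bis(triisopropylsilyloxy)benzaldehyde | O=Cc1cc(O[Si](C(C)C)(C(C)C)C(C)C)cc(O[Si](C(C)C)(C(C)C)C(C)C)c1 | intermediate
23 | 1-ethynyl-3,5-bis(triisopropylsilyloxy)benzene | C#Cc1cc(O[Si](C(C)C)(C(C)C)C(C)C)cc(O[Si](C(C)C)(C(C)C)C(C)C)c1 | intermediate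
24 | 2,4-dihydroxybenzaldehyde | O=Cc1ccc(O)cc1O | starting material
25 | 2,4-dihydroxy-5-iodobenzaldehyde | O=Cc1cc(I)c(O)cc1O | intermediate
26 | 5-{[3,5-bis(triisopropylsilyloxy)phenyl]ethynyl}-2,4-dihydroxybenzaldehyde | O=Cc1cc(C#Cc2cc(O[Si](C(C)C)(C(C)C)C(C)C)cc(O[Si](C(C)C)(C(C)C)C(C)C)c2)c(O)cc1O | intermediate
27 | 2-[3,5-bis(triisopropylsilyloxy)phenyl]-6-hydroxy-1-benzofuran-5-carbaldehyde | O=Cc1cc2cc(-c3cc(O[Si](C(C)C)(C(C)C)C(C)C)cc(O[Si](C(C)C)(C(C)C)C(C)C)c3)oc2cc1O | intermediate
28 | 2-[3,5-bis(triisopropylsilyloxy)phenyl]-6-(triisopropylsilyloxy)-1-benzofuran-5-carbaldehyde | O=Cc1cc2cc(-c3cc(O[Si](C(C)C)(C(C)C)C(C)C)cc(O[Si](C(C)C)(C(C)C)C(C)C)c3)oc2cc1O[Si](C(C)C)(C(C)C)C(C)C | intermediate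
29 | 4-bromobenzene-1,3-diol | Oc1ccc(Br)c(O)c1 | starting material
30 | 1-bromo-2,4-bis(methoxymethoxy)benzene | COCOc1ccc(Br)c(OCOC)c1 | intermediate
31 | [3-bromo-2,6-bis(methoxymethoxy)phenyl]lithium | COCOc1ccc(Br)c(OCOC)c1[Li] | intermediate
32 | 1-bromo-2,4-bis(methoxymethoxy)-3-(3-methylbut-2-en-1-yl)benzene | COCOc1ccc(Br)c(OCOC)c1CC=C(C)C | intermediate
33 | lithium enolate of 20 (OLi trans to C5) | CO/C(O[Li])=C\[C@@H](c1ccc(O[Si](C(C)C)(C(C)C)C(C)C)cc1O[Si](C(C)C)(C(C)C)C(C)C)C/C(C)=C\[Si](C)(C)C | intermediate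
34 | methyl (3S,5Z)-3-[2,4-bis(TIPSO)phenyl]-2-{hydroxy[2-(3,5-bis(TIPSO)phenyl)-6-(TIPSO)-1-benzofuran-5-yl]methyl}-5-methyl-6-(trimethylsilyl)hex-5-enoate, mixture at the carbinol carbon and at C2 of the chain | COC(=O)C(C(O)c1cc2cc(-c3cc(O[Si](C(C)C)(C(C)C)C(C)C)cc(O[Si](C(C)C)(C(C)C)C(C)C)c3)oc2cc1O[Si](C(C)C)(C(C)C)C(C)C)[C@@H](c1ccc(O[Si](C(C)C)(C(C)C)C(C)C)cc1O[Si](C(C)C)(C(C)C)C(C)C)C/C(C)=C\[Si](C)(C)C | intermediate
35 | methyl (3R,5S)-5-[2,4-bis(TIPSO)phenyl]-3-[2-(3,5-bis(TIPSO)phenyl)-6-(TIPSO)-1-benzofuran-5-yl]-1-methylcyclohex-1-ene-4-carboxylate, C4 epimers | COC(=O)C1[C@@H](c2ccc(O[Si](C(C)C)(C(C)C)C(C)C)cc2O[Si](C(C)C)(C(C)C)C(C)C)CC(C)=C[C@H]1c1cc2cc(-c3cc(O[Si](C(C)C)(C(C)C)C(C)C)cc(O[Si](C(C)C)(C(C)C)C(C)C)c3)oc2cc1O[Si](C(C)C)(C(C)C)C(C)C | intermediate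
36 | [(3R,5S)-5-(2,4-bis(TIPSO)phenyl)-3-(2-(3,5-bis(TIPSO)phenyl)-6-(TIPSO)-1-benzofuran-5-yl)-1-methylcyclohex-1-en-4-yl]methanol, C4 epimers | OCC1[C@@H](c2ccc(O[Si](C(C)C)(C(C)C)C(C)C)cc2O[Si](C(C)C)(C(C)C)C(C)C)CC(C)=C[C@H]1c1cc2cc(-c3cc(O[Si](C(C)C)(C(C)C)C(C)C)cc(O[Si](C(C)C)(C(C)C)C(C)C)c3)oc2cc1O[Si](C(C)C)(C(C)C)C(C)C | intermediate
37 | (3R,5S)-5-[2,4-bis(TIPSO)phenyl]-3-[2-(3,5-bis(TIPSO)phenyl)-6-(TIPSO)-1-benzofuran-5-yl]-1-methylcyclohex-1-ene-4-carbaldehyde, C4 epimers | O=CC1[C@@H](c2ccc(O[Si](C(C)C)(C(C)C)C(C)C)cc2O[Si](C(C)C)(C(C)C)C(C)C)CC(C)=C[C@H]1c1cc2cc(-c3cc(O[Si](C(C)C)(C(C)C)C(C)C)cc(O[Si](C(C)C)(C(C)C)C(C)C)c3)oc2cc1O[Si](C(C)C)(C(C)C)C(C)C | intermediate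
38 | (3R,4R,5S)-5-[2,4-bis(TIPSO)phenyl]-3-[2-(3,5-bis(TIPSO)phenyl)-6-(TIPSO)-1-benzofuran-5-yl]-1-methylcyclohex-1-ene-4-carbaldehyde | O=C[C@@H]1[C@@H](c2ccc(O[Si](C(C)C)(C(C)C)C(C)C)cc2O[Si](C(C)C)(C(C)C)C(C)C)CC(C)=C[C@H]1c1cc2cc(-c3cc(O[Si](C(C)C)(C(C)C)C(C)C)cc(O[Si](C(C)C)(C(C)C)C(C)C)c3)oc2cc1O[Si](C(C)C)(C(C)C)C(C)C | intermediate
39 | [2,4-bis(methoxymethoxy)-3-(3-methylbut-2-en-1-yl)phenyl]lithium | COCOc1ccc([Li])c(OCOC)c1CC=C(C)C | intermediate
40 | carbinol: [2,4-bis(MOM-oxy)-3-prenylphenyl][(3R,4R,5S)-5-(2,4-bis(TIPSO)phenyl)-3-(2-(3,5-bis(TIPSO)phenyl)-6-(TIPSO)-1-benzofuran-5-yl)-1-methylcyclohex-1-en-4-yl]methanol, carbinol epimers | CC(C)=CCc1c(OCOC)ccc(C(O)[C@@H]2[C@@H](c3ccc(O[Si](C(C)C)(C(C)C)C(C)C)cc3O[Si](C(C)C)(C(C)C)C(C)C)CC(C)=C[C@H]2c2cc3cc(-c4cc(O[Si](C(C)C)(C(C)C)C(C)C)cc(O[Si](C(C)C)(C(C)C)C(C)C)c4)oc3cc2O[Si](C(C)C)(C(C)C)C(C)C)c1OCOC | intermediate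
41 | ketone: bis-MOM (ring A) penta-TIPS ether of the target, (3R,4R,5S) | CC(C)=CCc1c(OCOC)ccc(C(=O)[C@@H]2[C@@H](c3ccc(O[Si](C(C)C)(C(C)C)C(C)C)cc3O[Si](C(C)C)(C(C)C)C(C)C)CC(C)=C[C@H]2c2cc3cc(-c4cc(O[Si](C(C)C)(C(C)C)C(C)C)cc(O[Si](C(C)C)(C(C)C)C(C)C)c4)oc3cc2O[Si](C(C)C)(C(C)C)C(C)C)c1OCOC | intermediate
42 | penta-TIPS ether of the target with free ring A hydroxyls, (3R,4R,5S) | CC(C)=CCc1c(O)ccc(C(=O)[C@@H]2[C@@H](c3ccc(O[Si](C(C)C)(C(C)C)C(C)C)cc3O[Si](C(C)C)(C(C)C)C(C)C)CC(C)=C[C@H]2c2cc3cc(-c4cc(O[Si](C(C)C)(C(C)C)C(C)C)cc(O[Si](C(C)C)(C(C)C)C(C)C)c4)oc3cc2O[Si](C(C)C)(C(C)C)C(C)C)c1O | intermediate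
43 | [(3R,4R,5S)-5-(2,4-dihydroxyphenyl)-3-(2-(3,5-dihydroxyphenyl)-6-hydroxy-1-benzofuran-5-yl)-1-methylcyclohex-1-en-4-yl][2,4-dihydroxy-3-(3-methylbut-2-en-1-yl)phenyl]methanone | CC(C)=CCc1c(O)ccc(C(=O)[C@@H]2[C@@H](c3ccc(O)cc3O)CC(C)=C[C@H]2c2cc3cc(-c4cc(O)cc(O)c4)oc3cc2O)c1O | target

## Step count and risk

Total step count: 24. Longest linear sequence: 15 steps (steps 1–3, 6–9 and 17–24, from prop-2-yn-1-ol).

Least certain steps:

Step 18 (key step). The most likely failures are loss of the C4 proton from the C3 cation before the vinylsilane closes (giving the conjugated alkylidene ester), Lewis-acid retro-aldol cleavage, protodesilylation of the vinylsilane by adventitious acid, and loss of the ortho silyl group from the cation. All of these arise because the cation is long-lived and the vinylsilane is only a moderate nucleophile. The fallback builds the same ring by known reactions, closing C1=C2 by metathesis instead of C2–C3 by cation chemistry. It sets out from diazoketone 19 and aldehyde 28 and returns at 35.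
- Aldehyde 28 is converted by Wittig reaction with Ph3P=CHCO2Et into the E-acrylate F1 and reduced with i-Bu2AlH to the allylic alcohol F2.
- Wolff rearrangement of 19 (PhCO2Ag, Et3N, THF) in the presence of F2 gives the allylic ester F3.
- Ireland–Claisen rearrangement of F3 (LiN(i-Pr)2, Me3SiCl, THF without polar additive, −78 °C → rt) forms the C3–C4 bond through a chair transition state and gives the acid F4. The enolate geometry sets the 3,4-relationship, and the face anti to the C5 aryl group sets the 4,5-relationship.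
- Me3SiCHN2 gives the methyl ester F5, and protodesilylation (CF3CO2H, CH2Cl2, 0 °C) gives the diene F6.
- Ring-closing metathesis of F6 with the second-generation Grubbs catalyst RuCl2(H2IMes)(PCy3)(=CHPh) gives 35 as its all-trans isomer.

Step 17. The likely failures are poor facial selectivity at C4 (the aryl group and the allylic chain on C5 may not differ enough), retro-aldol on warming, and transfer of the ortho silyl group from the phenol oxygen to the new alkoxide. A further uncertainty is that the thermodynamic preference used in step 20 may be modest for a group on a cyclohexene carbon with only one syn-axial hydrogen. The fallback fixes C4 with the auxiliary instead of the substrate. It sets out from 19 and returns at 36.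
- Wolff rearrangement of 19 in THF/H2O gives the acid F7, which is attached to 11 (t-BuCOCl, Et3N, then LiCl) to give the imide F8.
- The boron aldol reaction of F8 (Bu2BOTf, i-Pr2NEt, CH2Cl2, −78 °C) with 28 gives the syn adduct F9. The R auxiliary and the C5 centre should both favour 4R, and the boron aldolate is not basic enough for silyl transfer.
- Cyclisation of F9 under the conditions of step 18 gives the imide F10, and LiBH4 in THF/MeOH cleaves the auxiliary to give 36 as the single 4R epimer.

Step 21. The likely failures are slow addition to an aldehyde flanked by two ortho-silyloxyaryl groups, and deprotonation at C4 by the basic aryllithium, which returns aldehyde and erodes C4. The fallback replaces carbonyl addition by an acyl cross-coupling. It sets out from 38 and 39 and returns at 41.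
- Pinnick oxidation of 38 (NaClO2, NaH2PO4, 2-methylbut-2-ene) gives the acid F11.
- 1-Chloro-N,N,2-trimethylprop-1-en-1-amine converts F11 under neutral conditions into the acid chloride F12.
- Aryllithium 39 is transmetalated with ZnCl2 to the arylzinc chloride F13, and Negishi coupling of F12 with F13 (Pd(PPh3)4, THF) gives ketone 41 directly.

Step 23. The likely failure is acid-promoted cyclisation of a freed ring A hydroxyl onto the prenyl group, or addition of methanol to it, before the second MOM ether has gone; partial loss of silyl ethers is a lesser concern. The fallback exchanges the ring A protecting group for one that fluoride removes. It sets out from 29 and 38 and returns at 43.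
- Diol 29 is protected with Me3SiCH2CH2OCH2Cl and i-Pr2NEt as the bis-SEM ether F14, which is lithiated and prenylated as in step 16 to give F15.
- Bromine–lithium exchange of F15 (n-BuLi, −78 °C) and addition to 38 give the carbinol F16, and Dess–Martin oxidation gives the ketone F17.
- Bu4NF in THF/DMPU at 50 °C then removes the two SEM groups and the five silyl ethers in one operation to give 43.

## Further compounds

F1 | step 18 | ethyl (E)-3-{2-[3,5-bis(TIPSO)phenyl]-6-(TIPSO)-1-benzofuran-5-yl}prop-2-enoate | CCOC(=O)/C=C/c1cc2cc(-c3cc(O[Si](C(C)C)(C(C)C)C(C)C)cc(O[Si](C(C)C)(C(C)C)C(C)C)c3)oc2cc1O[Si](C(C)C)(C(C)C)C(C)C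
F2 | step 18 | (E)-3-{2-[3,5-bis(TIPSO)phenyl]-6-(TIPSO)-1-benzofuran-5-yl}prop-2-en-1-ol | OC/C=C/c1cc2cc(-c3cc(O[Si](C(C)C)(C(C)C)C(C)C)cc(O[Si](C(C)C)(C(C)C)C(C)C)c3)oc2cc1O[Si](C(C)C)(C(C)C)C(C)C
F3 | step 18 | (E)-3-(benzofuran-5-yl)allyl ester of (3S,5Z)-3-[2,4-bis(TIPSO)phenyl]-5-methyl-6-(trimethylsilyl)hex-5-enoic acid | O=C(OC/C=C/c1cc2cc(-c3cc(O[Si](C(C)C)(C(C)C)C(C)C)cc(O[Si](C(C)C)(C(C)C)C(C)C)c3)oc2cc1O[Si](C(C)C)(C(C)C)C(C)C)C[C@@H](c1ccc(O[Si](C(C)C)(C(C)C)C(C)C)cc1O[Si](C(C)C)(C(C)C)C(C)C)C/C(C)=C\[Si](C)(C)C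
F4 | step 18 | Ireland–Claisen acid with ring C3 (benzofuranyl, vinyl), C4 (carboxyl) and C5 (aryl) set as in the target and the Z-vinylsilane retained | OC(=O)[C@@H]([C@@H](C=C)c1cc2cc(-c3cc(O[Si](C(C)C)(C(C)C)C(C)C)cc(O[Si](C(C)C)(C(C)C)C(C)C)c3)oc2cc1O[Si](C(C)C)(C(C)C)C(C)C)[C@@H](c1ccc(O[Si](C(C)C)(C(C)C)C(C)C)cc1O[Si](C(C)C)(C(C)C)C(C)C)C/C(C)=C\[Si](C)(C)C
F5 | step 18 | methyl ester of F4 | COC(=O)[C@@H]([C@@H](C=C)c1cc2cc(-c3cc(O[Si](C(C)C)(C(C)C)C(C)C)cc(O[Si](C(C)C)(C(C)C)C(C)C)c3)oc2cc1O[Si](C(C)C)(C(C)C)C(C)C)[C@@H](c1ccc(O[Si](C(C)C)(C(C)C)C(C)C)cc1O[Si](C(C)C)(C(C)C)C(C)C)C/C(C)=C\[Si](C)(C)C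
F6 | step 18 | protodesilylated diene: methyl ester with a vinyl group on C3 and a 2-methylallyl group on C5 | COC(=O)[C@@H]([C@@H](C=C)c1cc2cc(-c3cc(O[Si](C(C)C)(C(C)C)C(C)C)cc(O[Si](C(C)C)(C(C)C)C(C)C)c3)oc2cc1O[Si](C(C)C)(C(C)C)C(C)C)[C@@H](c1ccc(O[Si](C(C)C)(C(C)C)C(C)C)cc1O[Si](C(C)C)(C(C)C)C(C)C)CC(C)=C
F7 | step 17 | (3S,5Z)-3-[2,4-bis(TIPSO)phenyl]-5-methyl-6-(trimethylsilyl)hex-5-enoic acid | OC(=O)C[C@@H](c1ccc(O[Si](C(C)C)(C(C)C)C(C)C)cc1O[Si](C(C)C)(C(C)C)C(C)C)C/C(C)=C\[Si](C)(C)C
F8 | step 17 | (R)-4-benzyl-3-[(3S,5Z)-3-(2,4-bis(TIPSO)phenyl)-5-methyl-6-(trimethylsilyl)hex-5-enoyl]-1,3-oxazolidin-2-one | O=C1OC[C@@H](Cc2ccccc2)N1C(=O)C[C@@H](c1ccc(O[Si](C(C)C)(C(C)C)C(C)C)cc1O[Si](C(C)C)(C(C)C)C(C)C)C/C(C)=C\[Si](C)(C)C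
F9 | step 17 | syn-aldol adduct of F8 with 28 (ring C4 = R, C5 = S) | O=C1OC[C@@H](Cc2ccccc2)N1C(=O)[C@@H]([C@@H](O)c1cc2cc(-c3cc(O[Si](C(C)C)(C(C)C)C(C)C)cc(O[Si](C(C)C)(C(C)C)C(C)C)c3)oc2cc1O[Si](C(C)C)(C(C)C)C(C)C)[C@@H](c1ccc(O[Si](C(C)C)(C(C)C)C(C)C)cc1O[Si](C(C)C)(C(C)C)C(C)C)C/C(C)=C\[Si](C)(C)C
F10 | step 17 | (3R,4R,5S)-cyclohexene N-acyl oxazolidinone (imide analogue of all-trans 35) | O=C1OC[C@@H](Cc2ccccc2)N1C(=O)[C@@H]1[C@@H](c2ccc(O[Si](C(C)C)(C(C)C)C(C)C)cc2O[Si](C(C)C)(C(C)C)C(C)C)CC(C)=C[C@H]1c1cc2cc(-c3cc(O[Si](C(C)C)(C(C)C)C(C)C)cc(O[Si](C(C)C)(C(C)C)C(C)C)c3)oc2cc1O[Si](C(C)C)(C(C)C)C(C)C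
F11 | step 21 | (3R,4R,5S)-cyclohexene-4-carboxylic acid corresponding to 38 | OC(=O)[C@@H]1[C@@H](c2ccc(O[Si](C(C)C)(C(C)C)C(C)C)cc2O[Si](C(C)C)(C(C)C)C(C)C)CC(C)=C[C@H]1c1cc2cc(-c3cc(O[Si](C(C)C)(C(C)C)C(C)C)cc(O[Si](C(C)C)(C(C)C)C(C)C)c3)oc2cc1O[Si](C(C)C)(C(C)C)C(C)C
F12 | step 21 | acid chloride of F11 | ClC(=O)[C@@H]1[C@@H](c2ccc(O[Si](C(C)C)(C(C)C)C(C)C)cc2O[Si](C(C)C)(C(C)C)C(C)C)CC(C)=C[C@H]1c1cc2cc(-c3cc(O[Si](C(C)C)(C(C)C)C(C)C)cc(O[Si](C(C)C)(C(C)C)C(C)C)c3)oc2cc1O[Si](C(C)C)(C(C)C)C(C)C
F13 | step 21 | [2,4-bis(methoxymethoxy)-3-(3-methylbut-2-en-1-yl)phenyl]zinc chloride | COCOc1ccc([Zn]Cl)c(OCOC)c1CC=C(C)C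
F14 | step 23 | 1-bromo-2,4-bis{[2-(trimethylsilyl)ethoxy]methoxy}benzene | C[Si](C)(C)CCOCOc1ccc(Br)c(OCOCC[Si](C)(C)C)c1
F15 | step 23 | 1-bromo-3-(3-methylbut-2-en-1-yl)-2,4-bis{[2-(trimethylsilyl)ethoxy]methoxy}benzene | C[Si](C)(C)CCOCOc1ccc(Br)c(OCOCC[Si](C)(C)C)c1CC=C(C)C
F16 | step 23 | bis-SEM analogue of carbinol 40 | CC(C)=CCc1c(OCOCC[Si](C)(C)C)ccc(C(O)[C@@H]2[C@@H](c3ccc(O[Si](C(C)C)(C(C)C)C(C)C)cc3O[Si](C(C)C)(C(C)C)C(C)C)CC(C)=C[C@H]2c2cc3cc(-c4cc(O[Si](C(C)C)(C(C)C)C(C)C)cc(O[Si](C(C)C)(C(C)C)C(C)C)c4)oc3cc2O[Si](C(C)C)(C(C)C)C(C)C)c1OCOCC[Si](C)(C)C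
F17 | step 23 | bis-SEM analogue of ketone 41 | CC(C)=CCc1c(OCOCC[Si](C)(C)C)ccc(C(=O)[C@@H]2[C@@H](c3ccc(O[Si](C(C)C)(C(C)C)C(C)C)cc3O[Si](C(C)C)(C(C)C)C(C)C)CC(C)=C[C@H]2c2cc3cc(-c4cc(O[Si](C(C)C)(C(C)C)C(C)C)cc(O[Si](C(C)C)(C(C)C)C(C)C)c4)oc3cc2O[Si](C(C)C)(C(C)C)C(C)C)c1OCOCC[Si](C)(C)C
A1 | alternative 1 | all-trans cyclohexene ketone, hexakis(methoxymethyl) ether of the target with the 2'-hydroxyl free | O=C(c1ccc(OCOC)c(CC=C(C)C)c1O)[C@@H]1[C@@H](c2ccc(OCOC)cc2OCOC)CC(C)=C[C@H]1c1cc2cc(-c3cc(OCOC)cc(OCOC)c3)oc2cc1OCOC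
A2 | alternative 1 | donor–acceptor cyclobutane (ring C4, C5, C6, C1) with methyl and E-styryl on C1 and the ring A ketone on C4 | O=C(c1ccc(OCOC)c(CC=C(C)C)c1O)C1[C@@H](c2ccc(OCOC)cc2OCOC)CC1(C)/C=C/c1cc2cc(-c3cc(OCOC)cc(OCOC)c3)oc2cc1OCOC
A3 | alternative 2 | ring A phenol with C4' triisopropylsilyl ether and C7 as a silylated carbinol | CC(C)=CCc1c(O[Si](C(C)C)(C(C)C)C(C)C)ccc(C(O[Si](C)(C)C(C)(C)C)[C@@H]2[C@@H](c3ccc(O[Si](C)(C)C(C)(C)C)cc3O[Si](C)(C)C(C)(C)C)CC(C)=C[C@H]2c2cc3cc(-c4cc(O[Si](C)(C)C(C)(C)C)cc(O[Si](C)(C)C(C)(C)C)c4)oc3cc2O[Si](C)(C)C(C)(C)C)c1O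
A4 | alternative 2 | E-configured α-diazo enone carrying the complete cyclohexene core at its γ-carbinol carbon | [N-]=[N+]=CC(=O)/C=C/C(O[Si](C)(C)C(C)(C)C)[C@@H]1[C@@H](c2ccc(O[Si](C)(C)C(C)(C)C)cc2O[Si](C)(C)C(C)(C)C)CC(C)=C[C@H]1c1cc2cc(-c3cc(O[Si](C)(C)C(C)(C)C)cc(O[Si](C)(C)C(C)(C)C)c3)oc2cc1O[Si](C)(C)C(C)(C)C
A5 | alternative 2 | triisopropyl[(5-methylhex-4-en-1-yn-1-yl)oxy]silane | CC(C)=CCC#CO[Si](C(C)C)(C(C)C)C(C)C
A6 | alternative 3 | hepta-TBS ether of the target | O=C(c1ccc(O[Si](C)(C)C(C)(C)C)c(CC=C(C)C)c1O[Si](C)(C)C(C)(C)C)[C@@H]1[C@@H](c2ccc(O[Si](C)(C)C(C)(C)C)cc2O[Si](C)(C)C(C)(C)C)CC(C)=C[C@H]1c1cc2cc(-c3cc(O[Si](C)(C)C(C)(C)C)cc(O[Si](C)(C)C(C)(C)C)c3)oc2cc1O[Si](C)(C)C(C)(C)C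
A7 | alternative 3 | open-chain ring A ketone with C3 set, Z-alkene C1=C2 and C5 benzylic acetate | O=C(c1ccc(O[Si](C)(C)C(C)(C)C)c(CC=C(C)C)c1O[Si](C)(C)C(C)(C)C)C[C@H](c1cc2cc(-c3cc(O[Si](C)(C)C(C)(C)C)cc(O[Si](C)(C)C(C)(C)C)c3)oc2cc1O[Si](C)(C)C(C)(C)C)/C=C(/C)CC(OC(C)=O)c1ccc(O[Si](C)(C)C(C)(C)C)cc1O[Si](C)(C)C(C)(C)C
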